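**Retrosynthetic overview**
- The target is the mono-O-prenyl ether of (−)-pinoresinol. The prenyl group goes on last but one (Williamson) and a silyl ether comes off last, so the acid- and hydrogenation-sensitive allyl ether never meets the harsh steps.
- Both tetrahydrofuran rings come from one acid-mediated double cyclodehydration of a 2,3-bis(aryl-hydroxymethyl)butane-1,4-diol. The ring at the benzyloxyaryl carbinol closes first, then the second ring. The two bridgehead carbons are already fixed at that point.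
- The tetraol comes from LiAlH4 reduction of a 3-(aryl-hydroxymethyl)-4-aroyl-5-menthyloxy-butanolide.
- Key C–C bonds: intermolecular Michael addition of a lithiated 2-aryl-1,3-dithiane to (5S)-5-menthyloxy-2(5H)-furanone, then intermolecular aldol addition of the resulting lactone enolate to O-benzylvanillin, in one pot.
- Starting materials: vanillin, O-benzylvanillin, furfural, (+)-menthol (recovered in step 7; natural (−)-menthol would give the enantiomeric skeleton) and prenyl bromide.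

Assumption: the SMILES is read as (1R,3aS,4R,6aS), both aryl groups exo. Carbinol carbons that form as epimer mixtures and are re-set in step 8 are written without configuration.

**Route**

Step 1
Reactants: 1 vanillin (4-hydroxy-3-methoxybenzaldehyde)
Product: 2 4-(1,3-dithian-2-yl)-2-methoxyphenol
Conditions: HS(CH2)3SH, BF3·OEt2 (cat.), CH2Cl2, 0 °C → rt
Reagents that add atoms: propane-1,3-dithiol (SCCCS)
Why: Lewis-acid-catalysed dithioacetalisation of the aldehyde gives the acyl-anion precursor and tolerates the free phenol.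

Step 2
Reactants: 2 4-(1,3-dithian-2-yl)-2-methoxyphenol
Product: 3 2-[3-methoxy-4-(triisopropylsilyloxy)phenyl]-1,3-dithiane
Conditions: TIPSCl, imidazole, DMF, rt
Reagents that add atoms: triisopropylsilyl chloride (CC(C)[Si](Cl)(C(C)C)C(C)C)
Why: Phenol silylation; the aryl TIPS ether survives n-BuLi, LiAlH4, catalytic acid and hydrogenolysis and is removed by fluoride at the end.

Step 3
Reactants: 4 furfural (furan-2-carbaldehyde)
Product: 6 5-hydroxyfuran-2(5H)-one (racemic), via furfural endoperoxide 5 (not isolated)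
Conditions: O2, hν (visible), methylene blue (C16H18ClN3S, cat.), MeOH, 20 °C
Reagents that add atoms: oxygen (O=O)
Why: Dye-sensitised singlet-oxygen [4+2] cycloaddition to the furan, then methanolysis of the endoperoxide, which expels the formyl carbon as methyl formate.

Step 4
Reactants: 6 5-hydroxyfuran-2(5H)-one; 7 (+)-menthol [(1S,2R,5S)-5-methyl-2-(propan-2-yl)cyclohexan-1-ol]
Product: 9 (5S)-5-[(1S,2R,5S)-menthyloxy]furan-2(5H)-one, via (5R)-epimer 8 (not isolated)
Conditions: p-TsOH (cat.), toluene, reflux, Dean–Stark; crystallise from petroleum ether, re-equilibrate mother liquor with the acid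
Reagents that add atoms: none
Why: Acid-catalysed acetalisation gives both C5 epimers, which interconvert through the oxocarbenium ion; the (5S) diastereomer (mirror image of the crystalline (5R) acetal of natural menthol) crystallises, so a crystallisation-induced diastereomer transformation sets C5.

Step 5
Reactants: 3 2-[3-methoxy-4-(triisopropylsilyloxy)phenyl]-1,3-dithiane; 9 (5S)-5-[(1S,2R,5S)-menthyloxy]furan-2(5H)-one; 10 4-(benzyloxy)-3-methoxybenzaldehyde
Product: 13 (3R,4S,5S)-3-[(4-benzyloxy-3-methoxyphenyl)(hydroxy)methyl]-4-{2-[3-methoxy-4-(triisopropylsilyloxy)phenyl]-1,3-dithian-2-yl}-5-[(1S,2R,5S)-menthyloxy]dihydrofuran-2(3H)-one (carbinol epimers), via 2-lithio-1,3-dithiane 11 (not isolated), via lithium enolate 12 (not isolated)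
Conditions: n-BuLi, THF, −78 °C; then 9, −78 °C; then 10, −78 °C; AcOH quench at −78 °C
Reagents that add atoms: none
Why: Tandem Michael addition–aldol reaction: the soft sulfur-stabilised benzylic anion adds 1,4 to the butenolide anti to the C5 menthyloxy group (sets C4 as S), the lactone enolate then adds to the aldehyde anti to the bulky C4 substituent (sets C3 as R), and the new carbinol carbon is left uncontrolled because step 8 re-sets it.

Step 6
Reactants: 13 aldol adduct
Product: 14 (3R,4S,5S)-3-[(4-benzyloxy-3-methoxyphenyl)(hydroxy)methyl]-4-[3-methoxy-4-(triisopropylsilyloxy)benzoyl]-5-[(1S,2R,5S)-menthyloxy]dihydrofuran-2(3H)-one (carbinol epimers)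
Conditions: Hg(ClO4)2·3H2O, CaCO3, THF/H2O (5:1), 0 °C → rt
Reagents that add atoms: water (O)
Why: Thiophile-assisted hydrolysis of the dithioacetal (unmasking of the acyl-anion equivalent) under carbonate buffering, which spares the menthyl acetal, silyl ether and benzyl ether; C4 is already in its all-trans arrangement.

Step 7
Reactants: 14 keto lactone
Product: 15 (2S,3S)-2-[(4-benzyloxy-3-methoxyphenyl)(hydroxy)methyl]-3-{hydroxy[3-methoxy-4-(triisopropylsilyloxy)phenyl]methyl}butane-1,4-diol (epimers at both carbinol carbons)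
Conditions: LiAlH4, THF, 0 °C → rt; H2O/aq. NaOH work-up
Reagents that add atoms: none
Why: Hydride reduction takes the ketone to the carbinol, the lactone carbonyl to CH2OH and the acylal carbon C5 (aldehyde level, released with menthol) to CH2OH, while the two central stereocentres are untouched.

Step 8
Reactants: 15 tetraol
Product: 17 (1R,3aS,4R,6aS)-1-[4-(benzyloxy)-3-methoxyphenyl]-4-[3-methoxy-4-(triisopropylsilyloxy)phenyl]tetrahydro-1H,3H-furo[3,4-c]furan, via tetrahydrofuran diol 16 (not isolated)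
Conditions: CSA (0.1 equiv), CH2Cl2 (0.01 M), 4 Å MS, 0 °C → rt; Et3N quench
Reagents that add atoms: none
Why: SN1 double cyclodehydration: each p-oxygenated benzylic alcohol ionises to a quinone-methide-like cation that is trapped 5-exo by the CH2OH of the other central carbon on the face that puts the aryl trans to the neighbouring ring substituent (exo, R), so the carbinol epimer mixture converges and the cis ring fusion follows from the fixed (S,S) centres.

Step 9
Reactants: 17 benzyl-protected furofuran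
Product: 18 4-{(1R,3aS,4R,6aS)-4-[3-methoxy-4-(triisopropylsilyloxy)phenyl]tetrahydro-1H,3H-furo[3,4-c]furan-1-yl}-2-methoxyphenol
Conditions: H2 (1 atm), Pd/C (10%), EtOAc, rt, stopped at full conversion
Reagents that add atoms: none
Why: Catalytic hydrogenolysis; under neutral conditions the aryl benzyl ether cleaves much faster than the dialkyl benzylic C–O bonds of the furofuran, and the silyl ether is inert.

Step 10
Reactants: 18 monophenol; 19 prenyl bromide (1-bromo-3-methylbut-2-ene)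
Product: 20 (1R,3aS,4R,6aS)-1-[3-methoxy-4-(3-methylbut-2-enyloxy)phenyl]-4-[3-methoxy-4-(triisopropylsilyloxy)phenyl]tetrahydro-1H,3H-furo[3,4-c]furan
Conditions: K2CO3, acetone, rt → 40 °C
Reagents that add atoms: none
Why: Williamson ether synthesis (SN2 of the phenoxide on the primary allylic bromide); anhydrous carbonate in acetone favours O-alkylation and leaves the aryl silyl ether alone.

Step 11
Reactants: 20 silyl ether
Product: 21 target, 4-{(1R,3aS,4R,6aS)-4-[3-methoxy-4-(3-methylbut-2-enyloxy)phenyl]tetrahydro-1H,3H-furo[3,4-c]furan-1-yl}-2-methoxyphenol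
Conditions: Bu4NF, AcOH, THF, 0 °C
Reagents that add atoms: none
Why: Fluoride-mediated desilylation driven by the Si–F bond; the buffered medium leaves the prenyl ether and the benzylic ethers (all four stereocentres) untouched.

**Compound list**

1 | vanillin (4-hydroxy-3-methoxybenzaldehyde) | O=Cc1ccc(O)c(OC)c1 | starting material
2 | 4-(1,3-dithian-2-yl)-2-methoxyphenol | COc1cc(C2SCCCS2)ccc1O | intermediate
3 | 2-[3-methoxy-4-(triisopropylsilyloxy)phenyl]-1,3-dithiane | COc1cc(C2SCCCS2)ccc1O[Si](C(C)C)(C(C)C)C(C)C | intermediate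
4 | furfural (furan-2-carbaldehyde) | O=Cc1ccco1 | starting material
5 | furfural endoperoxide (2,3,7-trioxabicyclo[2.2.1]hept-5-ene-1-carbaldehyde, racemic) | O=CC12C=CC(OO1)O2 | intermediate
6 | 5-hydroxyfuran-2(5H)-one (racemic) | O=C1C=CC(O)O1 | intermediate
7 | (+)-menthol, (1S,2R,5S)-5-methyl-2-(propan-2-yl)cyclohexan-1-ol | O[C@H]1C[C@@H](C)CC[C@@H]1C(C)C | starting material
8 | (5R)-5-[(1S,2R,5S)-menthyloxy]furan-2(5H)-one | O=C1C=C[C@H](O[C@H]2C[C@@H](C)CC[C@@H]2C(C)C)O1 | intermediate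
9 | (5S)-5-[(1S,2R,5S)-menthyloxy]furan-2(5H)-one | O=C1C=C[C@@H](O[C@H]2C[C@@H](C)CC[C@@H]2C(C)C)O1 | intermediate
10 | 4-(benzyloxy)-3-methoxybenzaldehyde | O=Cc1ccc(OCc2ccccc2)c(OC)c1 | starting material
11 | 2-lithio-2-[3-methoxy-4-(triisopropylsilyloxy)phenyl]-1,3-dithiane | [Li]C1(SCCCS1)c1ccc(O[Si](C(C)C)(C(C)C)C(C)C)c(OC)c1 | intermediate
12 | lithium (4S,5S)-4-{2-[3-methoxy-4-(triisopropylsilyloxy)phenyl]-1,3-dithian-2-yl}-5-[(1S,2R,5S)-menthyloxy]-4,5-dihydrofuran-2-olate | [Li]OC1=C[C@H](C2(SCCCS2)c2ccc(O[Si](C(C)C)(C(C)C)C(C)C)c(OC)c2)[C@@H](O[C@H]2C[C@@H](C)CC[C@@H]2C(C)C)O1 | intermediate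
13 | (3R,4S,5S)-3-[(4-benzyloxy-3-methoxyphenyl)(hydroxy)methyl]-4-{2-[3-methoxy-4-(triisopropylsilyloxy)phenyl]-1,3-dithian-2-yl}-5-[(1S,2R,5S)-menthyloxy]dihydrofuran-2(3H)-one, carbinol epimers | O=C1O[C@H](O[C@H]2C[C@@H](C)CC[C@@H]2C(C)C)[C@@H](C2(SCCCS2)c2ccc(O[Si](C(C)C)(C(C)C)C(C)C)c(OC)c2)[C@@H]1C(O)c1ccc(OCc2ccccc2)c(OC)c1 | intermediate
14 | (3R,4S,5S)-3-[(4-benzyloxy-3-methoxyphenyl)(hydroxy)methyl]-4-[3-methoxy-4-(triisopropylsilyloxy)benzoyl]-5-[(1S,2R,5S)-menthyloxy]dihydrofuran-2(3H)-one, carbinol epimers | O=C1O[C@H](O[C@H]2C[C@@H](C)CC[C@@H]2C(C)C)[C@@H](C(=O)c2ccc(O[Si](C(C)C)(C(C)C)C(C)C)c(OC)c2)[C@@H]1C(O)c1ccc(OCc2ccccc2)c(OC)c1 | intermediate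
15 | (2S,3S)-2-[(4-benzyloxy-3-methoxyphenyl)(hydroxy)methyl]-3-{hydroxy[3-methoxy-4-(triisopropylsilyloxy)phenyl]methyl}butane-1,4-diol, carbinol epimers | OC[C@H]([C@@H](CO)C(O)c1ccc(O[Si](C(C)C)(C(C)C)C(C)C)c(OC)c1)C(O)c1ccc(OCc2ccccc2)c(OC)c1 | intermediate
16 | [(2R,3S,4S)-2-(4-benzyloxy-3-methoxyphenyl)-4-{hydroxy[3-methoxy-4-(triisopropylsilyloxy)phenyl]methyl}tetrahydrofuran-3-yl]methanol, carbinol epimers | OC[C@@H]1[C@H](C(O)c2ccc(O[Si](C(C)C)(C(C)C)C(C)C)c(OC)c2)CO[C@H]1c1ccc(OCc2ccccc2)c(OC)c1 | intermediate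
17 | (1R,3aS,4R,6aS)-1-[4-(benzyloxy)-3-methoxyphenyl]-4-[3-methoxy-4-(triisopropylsilyloxy)phenyl]tetrahydro-1H,3H-furo[3,4-c]furan | COc1cc([C@@H]2OC[C@@H]3[C@H]2CO[C@H]3c2ccc(OCc4ccccc4)c(OC)c2)ccc1O[Si](C(C)C)(C(C)C)C(C)C | intermediate
18 | 4-{(1R,3aS,4R,6aS)-4-[3-methoxy-4-(triisopropylsilyloxy)phenyl]tetrahydro-1H,3H-furo[3,4-c]furan-1-yl}-2-methoxyphenol | COc1cc([C@@H]2OC[C@@H]3[C@H]2CO[C@H]3c2ccc(O)c(OC)c2)ccc1O[Si](C(C)C)(C(C)C)C(C)C | intermediate
19 | prenyl bromide (1-bromo-3-methylbut-2-ene) | CC(C)=CCBr | starting material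
20 | (1R,3aS,4R,6aS)-1-[3-methoxy-4-(3-methylbut-2-enyloxy)phenyl]-4-[3-methoxy-4-(triisopropylsilyloxy)phenyl]tetrahydro-1H,3H-furo[3,4-c]furan | COc1cc([C@@H]2OC[C@@H]3[C@H]2CO[C@H]3c2ccc(OCC=C(C)C)c(OC)c2)ccc1O[Si](C(C)C)(C(C)C)C(C)C | intermediate
21 | 4-{(1R,3aS,4R,6aS)-4-[3-methoxy-4-(3-methylbut-2-enyloxy)phenyl]tetrahydro-1H,3H-furo[3,4-c]furan-1-yl}-2-methoxyphenol (CNP0185952.2) | COc1cc([C@@H]2OC[C@@H]3[C@H]2CO[C@H]3c2ccc(OCC=C(C)C)c(OC)c2)ccc1O | target

**Step count and risks**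

Total steps: 11. Longest linear sequence: 9 steps (furfural arm: steps 3, 4, 5, 6, 7, 8, 9, 10, 11; the vanillin arm 1, 2, 5–11 is equally long).

Most likely to fail:

Step 5 (tandem Michael–aldol). Three components must react in order at −78 °C. Possible failures are 1,2-addition of the dithiane anion, enolate quenching before the aldehyde reacts, and retro-aldol on warming. Fallback, setting out from 3 and 9 and coming back at 13: run the conjugate addition alone, quench with AcOH and isolate (4S,5S)-4-{2-[3-methoxy-4-(triisopropylsilyloxy)phenyl]-1,3-dithian-2-yl}-5-[(1S,2R,5S)-menthyloxy]dihydrofuran-2(3H)-one F1. After purification, deprotonate it in a separate directed aldol with lithium diisopropylamide (LiN(iPr)2) in THF at −78 °C, optionally transmetalate with ZnCl2 to suppress retro-aldol, and add 10. The aldehyde again enters anti to the C4 substituent and gives 13.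

Step 8 (double cyclodehydration). Exo,exo selectivity is kinetic. Acid can also epimerise the product toward the roughly 1:1 exo,exo/endo,exo equilibrium, close the benzylic cation onto the other benzylic hydroxyl to give a 2,5-diaryltetrahydrofuran, or cause oligomerisation. Fallback, setting out from 15 and coming back at 17: give up kinetic control and use thermodynamic recycling. Close 15 under the acid until all monocyclic material is consumed, then separate 17 by chromatography from the mono-endo epimers (1S,3aS,4R,6aS)-1-[4-(benzyloxy)-3-methoxyphenyl]-4-[3-methoxy-4-(triisopropylsilyloxy)phenyl]tetrahydro-1H,3H-furo[3,4-c]furan F2 and (1R,3aS,4S,6aS)-1-[4-(benzyloxy)-3-methoxyphenyl]-4-[3-methoxy-4-(triisopropylsilyloxy)phenyl]tetrahydro-1H,3H-furo[3,4-c]furan F3. Re-equilibrate the pooled F2 and F3 with CSA in CHCl3 at 50 °C (benzylic C–O re-ionisation) and harvest further 17 on each pass; the bridgehead carbons cannot epimerise.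

Step 9 (debenzylation). Over-reduction would open the furofuran at its benzylic C–O bonds. Fallback, setting out from 1, 19, 3 and 9 and coming back at 20: avoid the benzyl group and carry the prenyl ether from the start. Alkylate 1 with 19 (K2CO3, acetone) to give 3-methoxy-4-(3-methylbut-2-enyloxy)benzaldehyde F4 and use it in place of 10 in the step 5 protocol. This gives (3R,4S,5S)-3-{hydroxy[3-methoxy-4-(3-methylbut-2-enyloxy)phenyl]methyl}-4-{2-[3-methoxy-4-(triisopropylsilyloxy)phenyl]-1,3-dithian-2-yl}-5-[(1S,2R,5S)-menthyloxy]dihydrofuran-2(3H)-one F5. Hydrolyse the dithiane without a thiophilic metal, by S-alkylation (MeI, CaCO3, MeCN/H2O, 40 °C), which does not touch the trisubstituted alkene, to give (3R,4S,5S)-3-{hydroxy[3-methoxy-4-(3-methylbut-2-enyloxy)phenyl]methyl}-4-[3-methoxy-4-(triisopropylsilyloxy)benzoyl]-5-[(1S,2R,5S)-menthyloxy]dihydrofuran-2(3H)-one F6. LiAlH4 then gives (2S,3S)-2-{hydroxy[3-methoxy-4-(3-methylbut-2-enyloxy)phenyl]methyl}-3-{hydroxy[3-methoxy-4-(triisopropylsilyloxy)phenyl]methyl}butane-1,4-diol F7. Close F7 as in step 8 but hold it at 0 °C, where the catalytic acid should not cleave the aryl prenyl ether; this gives 20 directly, and step 11 follows.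

**Further compounds**

F1 | step 5 | (4S,5S)-4-{2-[3-methoxy-4-(triisopropylsilyloxy)phenyl]-1,3-dithian-2-yl}-5-[(1S,2R,5S)-menthyloxy]dihydrofuran-2(3H)-one | O=C1C[C@H](C2(SCCCS2)c2ccc(O[Si](C(C)C)(C(C)C)C(C)C)c(OC)c2)[C@@H](O[C@H]2C[C@@H](C)CC[C@@H]2C(C)C)O1
F2 | step 8 | (1S,3aS,4R,6aS)-1-[4-(benzyloxy)-3-methoxyphenyl]-4-[3-methoxy-4-(triisopropylsilyloxy)phenyl]tetrahydro-1H,3H-furo[3,4-c]furan | COc1cc([C@@H]2OC[C@@H]3[C@H]2CO[C@@H]3c2ccc(OCc4ccccc4)c(OC)c2)ccc1O[Si](C(C)C)(C(C)C)C(C)C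
F3 | step 8 | (1R,3aS,4S,6aS)-1-[4-(benzyloxy)-3-methoxyphenyl]-4-[3-methoxy-4-(triisopropylsilyloxy)phenyl]tetrahydro-1H,3H-furo[3,4-c]furan | COc1cc([C@H]2OC[C@@H]3[C@H]2CO[C@H]3c2ccc(OCc4ccccc4)c(OC)c2)ccc1O[Si](C(C)C)(C(C)C)C(C)C
F4 | step 9 | 3-methoxy-4-(3-methylbut-2-enyloxy)benzaldehyde | O=Cc1ccc(OCC=C(C)C)c(OC)c1
F5 | step 9 | (3R,4S,5S)-3-{hydroxy[3-methoxy-4-(3-methylbut-2-enyloxy)phenyl]methyl}-4-{2-[3-methoxy-4-(triisopropylsilyloxy)phenyl]-1,3-dithian-2-yl}-5-[(1S,2R,5S)-menthyloxy]dihydrofuran-2(3H)-one, carbinol epimers | O=C1O[C@H](O[C@H]2C[C@@H](C)CC[C@@H]2C(C)C)[C@@H](C2(SCCCS2)c2ccc(O[Si](C(C)C)(C(C)C)C(C)C)c(OC)c2)[C@@H]1C(O)c1ccc(OCC=C(C)C)c(OC)c1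
F6 | step 9 | (3R,4S,5S)-3-{hydroxy[3-methoxy-4-(3-methylbut-2-enyloxy)phenyl]methyl}-4-[3-methoxy-4-(triisopropylsilyloxy)benzoyl]-5-[(1S,2R,5S)-menthyloxy]dihydrofuran-2(3H)-one, carbinol epimers | O=C1O[C@H](O[C@H]2C[C@@H](C)CC[C@@H]2C(C)C)[C@@H](C(=O)c2ccc(O[Si](C(C)C)(C(C)C)C(C)C)c(OC)c2)[C@@H]1C(O)c1ccc(OCC=C(C)C)c(OC)c1
F7 | step 9 | (2S,3S)-2-{hydroxy[3-methoxy-4-(3-methylbut-2-enyloxy)phenyl]methyl}-3-{hydroxy[3-methoxy-4-(triisopropylsilyloxy)phenyl]methyl}butane-1,4-diol, carbinol epimers | OC[C@H]([C@@H](CO)C(O)c1ccc(O[Si](C(C)C)(C(C)C)C(C)C)c(OC)c1)C(O)c1ccc(OCC=C(C)C)c(OC)c1
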